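Retrosynthetic cuts, in order: (1) C2–C1′ between pyranone ring C and aryl ring B; (2) the prenyl C=C, back to allyl; (3) O1–C2 of dihydrofuran ring D, back to a phenol and an epoxide; (4) the epoxide oxygen and the C3–alkenyl bond, back to 3-allylsalicylaldehyde.
Forward: aldehyde → one-flask asymmetric alkenylation/epoxidation → fluoride-triggered 5-exo closure of ring D → allyl-to-prenyl cross metathesis → silylation. Rings A/C enter ready-made as 5,7-diacetoxychromone and are joined to ring B in the second-last step, and one flask then removes all masks.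
Enabling feature (benzofuran numbering for the B/D half): ring B is a 1,2,3-trisubstituted benzene (C3a, C7a–O, C7-prenyl), so C5–H, the future C1′, is the only aryl C–H with hydrogen on both sides. In ring C the C2=C3 bond is polarised by O1 and by C4=O in the same sense, toward aryl delivery at C2.
Two C–H carbons are therefore united in one flask (a formal dehydrogenative cross-coupling). The Bpin group is a transient activator made and consumed there, and neither half ever carries a halogen.
Stereochemistry: C3 comes from (−)-MIB-controlled Si-face alkenylzinc addition. C2 comes from A(1,3)-strain-controlled, oxygen-directed (threo) epoxidation followed by invertive epoxide opening, which gives the trans-(2R,3R) diol.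

Key step: step 7

Assumption: 3-allylsalicylaldehyde and 5,7-dihydroxychromone are taken as catalogue chemicals, and (−)-MIB is assumed to show with aldehyde 2 the same Si-face preference that it shows with other aryl aldehydes.

Step 1
Reactants: 1 3-allyl-2-hydroxybenzaldehyde
Product: 2 3-allyl-2-(triisopropylsilyloxy)benzaldehyde
Conditions: TIPSCl, imidazole, DMAP (cat.), DMF, 25 → 40 °C
Reagents that add atoms: chlorotriisopropylsilane, CC(C)[Si](Cl)(C(C)C)C(C)C
Why: Routine imidazole-promoted silylation of a phenol; the bulky TIPS ether removes the acidic, chelating OH that would spoil the zinc chemistry, resists O-to-O migration to the later alkoxide, and is kept as the fluoride-releasable trigger for ring closure.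

Step 2
Reactants: 2 3-allyl-2-(triisopropylsilyloxy)benzaldehyde
Product: 4 threo epoxy alcohol (R)-[3-allyl-2-(triisopropylsilyloxy)phenyl][(2S)-3,3-dimethyloxiran-2-yl]methanol, via alkenylzinc alkoxide 3 (not isolated)
Conditions: Me2C=CHMgBr (THF), ZnCl2, Et2O, 0 °C; 1,4-dioxane, filter off magnesium salts; (−)-MIB (10 mol %), toluene, 0 °C; then t-BuOOH (decane), Ti(OiPr)4 (20 mol %), −20 → 0 °C; aq NH4Cl
Reagents that add atoms: 2-methylprop-1-enylmagnesium bromide, CC(C)=C[Mg]Br; tert-butyl hydroperoxide, CC(C)(C)OO; zinc chloride, Cl[Zn]Cl (zinc is held by 3 only)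
Why: Amino-alcohol-catalysed asymmetric alkenylzinc addition to an aryl aldehyde is followed in the same flask by titanium-catalysed alkoxide-directed epoxidation: the (−)-MIB–zinc complex should deliver the alkenyl group to the Si face (S at the alkoxide stage, R by name once the epoxide is in place), A(1,3) strain with the Z-methyl group holds the carbinol C–H in the alkene plane so that the metal-bound peroxide reaches only the face syn to oxygen (threo, 2S), and the allyl group, having no directing oxygen, stays untouched.

Step 3
Reactants: 4 threo epoxy alcohol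
Product: 6 (2R,3R)-7-allyl-2-(2-hydroxypropan-2-yl)-2,3-dihydro-1-benzofuran-3-ol, via epoxy phenoxide 5 (not isolated)
Conditions: TBAF (1.1 equiv), THF, 0 → 25 °C; aq NH4Cl
Reagents that add atoms: none
Why: Fluoride cleaves the aryl silyl ether and the phenoxide opens the epoxide by base-mediated 5-exo-tet SN2 attack at the less substituted carbon, so C2 is set by clean inversion (2S epoxide to 2R ether), C3 is not touched, and the two substituents should end up trans.

Step 4
Reactants: 6 (2R,3R)-7-allyl diol
Product: 7 (2R,3R)-2-(2-hydroxypropan-2-yl)-7-(3-methylbut-2-en-1-yl)-2,3-dihydro-1-benzofuran-3-ol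
Conditions: 2-methyl-2-butene (large excess), second-generation Grubbs catalyst (5 mol %), 1,4-benzoquinone (10 mol %), CH2Cl2, 40 °C
Reagents that add atoms: 2-methyl-2-butene, CC=C(C)C
Why: Olefin cross metathesis of a terminal allylarene with excess 2-methyl-2-butene is the standard allyl-to-prenyl conversion; it is driven by loss of propene and tolerates free alcohols, and it is placed after the epoxidation so that the electron-rich prenyl alkene never meets an oxidant.

Step 5
Reactants: 7 (2R,3R)-7-prenyl diol
Product: 8 bis-TES ether (2R,3R)-7-(3-methylbut-2-en-1-yl)-3-(triethylsilyloxy)-2-[2-(triethylsilyloxy)propan-2-yl]-2,3-dihydro-1-benzofuran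
Conditions: TESOTf (2.5 equiv), 2,6-lutidine, CH2Cl2, −78 → 0 °C
Reagents that add atoms: triethylsilyl triflate, CC[Si](CC)(CC)OS(=O)(=O)C(F)(F)F
Why: Silyl triflate/2,6-lutidine silylation caps a secondary and a hindered tertiary alcohol together; the two ethers keep the alcohols from O-borylation, keep the benzylic carbinol from aerobic palladium oxidation, and, being poor leaving groups, keep C3 from ionising.

Step 6
Reactants: 9 5,7-dihydroxy-4H-chromen-4-one
Product: 10 4-oxo-4H-chromene-5,7-diyl diacetate
Conditions: Ac2O, pyridine, DMAP (cat.), 25 °C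
Reagents that add atoms: acetic anhydride, CC(=O)OC(C)=O
Why: Pyridine-promoted O-acetylation of both phenols (DMAP helps with the chelated 5-OH) removes the acidic protons that would bind divalent palladium, and aryl acetates should withstand the neutral, base-free coupling medium yet fall off under mild base.

Step 7
Reactants: 8 bis-TES ether; 10 4-oxo-4H-chromene-5,7-diyl diacetate
Product: 12 5,7-di-O-acetyl bis-TES ether of the target, via arylboronate 11 (not isolated)
Conditions: 8, [Ir(OMe)(cod)]2 (2 mol %), dtbpy (4 mol %), B2pin2 (1.0 equiv), THF, 70 °C; evaporate (removes HBpin); residue in DMF added slowly to 10 (2 equiv), Pd(OAc)2 (10 mol %), 1,10-phenanthroline (12 mol %), O2 (1 atm), DMF, 80 °C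
Reagents that add atoms: bis(pinacolato)diboron, CC1(C)OB(OC1(C)C)B1OC(C)(C)C(C)(C)O1 (its boryl group is held by 11 only; nothing from it remains in 12)
Why: A trivalent iridium tris(boryl) complex cleaves the least hindered aryl C–H bond of 8, and since C4–H lies next to C3a with its C3 silyloxy group and C6–H lies next to the prenyl CH2, only C5–H, which has hydrogen on both sides, should be borylated to give 11. After the solvent change 11 transmetalates to (phen)Pd(OAc)2, the aryl–palladium bond adds syn across C2=C3 of 10 with the aryl group going to C2 because the ring oxygen O1 (enol ether) and the C4 carbonyl (enone) polarise the double bond the same way, and the C3 palladium enolate epimerises through its O-bound form so that syn β-hydride elimination of H-2 restores the pyranone. The palladium hydride collapses to zerovalent palladium, which O2 returns to the divalent state, so the net change is the union of two C–H carbons with loss of two hydrogens. The closest known reaction types are the one-flask C–H borylation/cross-coupling sequence and the oxidative boron-Heck arylation of chromones and coumarins with arylboron reagents, an established entry to flavones. No ring is closed and no stereocentre is formed; C2 and C3 of ring D are spectators, shielded from alcohol oxidation and from ionisation by their silyl ethers. The selectivities needed are site selectivity (C5 over C4 and C6 in ring B, C2 over C3 in ring C), secured as described, and chemoselectivity over the prenyl group, secured because a trisubstituted unpolarised alkene hydroborates and inserts far more slowly than the polarised chromone double bond, which is moreover present in excess while 11 is fed in slowly to hold back homocoupling.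

Step 8
Reactants: 12 5,7-di-O-acetyl bis-TES ether of the target
Product: 14 target flavone CNP0172554.2, via bis-TES dihydroxyflavone 13 (not isolated)
Conditions: K2CO3 (2.5 equiv), MeOH–THF, 0 °C; AcOH to neutrality, evaporate; then TBAF–AcOH (1:1, 3 equiv), THF, 0 → 25 °C
Reagents that add atoms: none
Why: Carbonate-promoted transesterification cleaves the two aryl acetates and acetic-acid-buffered fluoride then cleaves both Si–O bonds at silicon, so no C–O bond at C2 or C3 is touched, no strong acid meets the ionisable benzylic alcohol or the prenyl group, and both stereocentres are carried through unchanged.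

Compound list
1 | 3-allyl-2-hydroxybenzaldehyde | C=CCc1cccc(C=O)c1O | starting material
2 | 3-allyl-2-(triisopropylsilyloxy)benzaldehyde | C=CCc1cccc(C=O)c1O[Si](C(C)C)(C(C)C)C(C)C | intermediate
3 | (2-methylprop-1-enyl)zinc alkoxide of (S)-1-[3-allyl-2-(triisopropylsilyloxy)phenyl]-3-methylbut-2-en-1-ol (not isolated) | CC(C)=C[C@H](O[Zn]C=C(C)C)c1cccc(CC=C)c1O[Si](C(C)C)(C(C)C)C(C)C | intermediate
4 | (R)-[3-allyl-2-(triisopropylsilyloxy)phenyl][(2S)-3,3-dimethyloxiran-2-yl]methanol (threo) | CC1(C)O[C@H]1[C@H](O)c2cccc(CC=C)c2O[Si](C(C)C)(C(C)C)C(C)C | intermediate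
5 | 2-allyl-6-{(R)-[(2S)-3,3-dimethyloxiran-2-yl](hydroxy)methyl}phenol, reacting as its tetrabutylammonium phenoxide (not isolated) | CC1(C)O[C@H]1[C@H](O)c2cccc(CC=C)c2O | intermediate
6 | (2R,3R)-7-allyl-2-(2-hydroxypropan-2-yl)-2,3-dihydro-1-benzofuran-3-ol (trans) | C=CCc1cccc2c1O[C@@H](C(C)(C)O)[C@@H]2O | intermediate
7 | (2R,3R)-2-(2-hydroxypropan-2-yl)-7-(3-methylbut-2-en-1-yl)-2,3-dihydro-1-benzofuran-3-ol | CC(C)=CCc1cccc2c1O[C@@H](C(C)(C)O)[C@@H]2O | intermediate
8 | (2R,3R)-7-(3-methylbut-2-en-1-yl)-3-(triethylsilyloxy)-2-[2-(triethylsilyloxy)propan-2-yl]-2,3-dihydro-1-benzofuran | CC(C)=CCc1cccc2c1O[C@@H](C(C)(C)O[Si](CC)(CC)CC)[C@@H]2O[Si](CC)(CC)CC | intermediate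
9 | 5,7-dihydroxy-4H-chromen-4-one | O=c1ccoc2cc(O)cc(O)c12 | starting material
10 | 4-oxo-4H-chromene-5,7-diyl diacetate | CC(=O)Oc1cc(OC(C)=O)c2c(=O)ccoc2c1 | intermediate
11 | 5-(4,4,5,5-tetramethyl-1,3,2-dioxaborolan-2-yl) derivative of 8, (2R,3R) (not isolated) | CC(C)=CCc1cc(B3OC(C)(C)C(C)(C)O3)cc2c1O[C@@H](C(C)(C)O[Si](CC)(CC)CC)[C@@H]2O[Si](CC)(CC)CC | intermediate
12 | 2-{(2R,3R)-7-(3-methylbut-2-en-1-yl)-3-(triethylsilyloxy)-2-[2-(triethylsilyloxy)propan-2-yl]-2,3-dihydro-1-benzofuran-5-yl}-4-oxo-4H-chromene-5,7-diyl diacetate | CC(C)=CCc1cc(-c3cc(=O)c4c(OC(C)=O)cc(OC(C)=O)cc4o3)cc2c1O[C@@H](C(C)(C)O[Si](CC)(CC)CC)[C@@H]2O[Si](CC)(CC)CC | intermediate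
13 | 5,7-dihydroxy analogue of 12, both TES ethers still in place, (2R,3R) (not isolated) | CC(C)=CCc1cc(-c3cc(=O)c4c(O)cc(O)cc4o3)cc2c1O[C@@H](C(C)(C)O[Si](CC)(CC)CC)[C@@H]2O[Si](CC)(CC)CC | intermediate
14 | 5,7-dihydroxy-2-[(2R,3R)-3-hydroxy-2-(2-hydroxypropan-2-yl)-7-(3-methylbut-2-en-1-yl)-2,3-dihydro-1-benzofuran-5-yl]-4H-chromen-4-one | CC(C)=CCc1cc(-c2cc(=O)c3c(O)cc(O)cc3o2)cc2c1O[C@@H](C(C)(C)O)[C@@H]2O | target

Total steps: 8. Longest linear sequence: 7 (steps 1, 2, 3, 4, 5, 7, 8).

Steps most likely to fail

Risk 1, step 7.
- **What may go wrong:** hydroboration or metal-hydride-induced migration of the prenyl double bond, oxidative homocoupling or hydroxylation of the boronate under O2, and sluggish insertion into the chromone double bond.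
- **Fallback (sets out from 6 and 10, returns at 12):** the halogen is placed by the innate para-directing effect of O1 before the prenyl alkene exists, and the chromone is made the nucleophile by polarity reversal. NBS in MeCN at 0 °C should brominate 6 para to the ring oxygen to give 7-allyl-5-bromo diol F1. Cross metathesis as in step 4 gives 5-bromo-7-prenyl diol F2, and silylation as in step 5 gives bis-TES aryl bromide F3. Diacetate 10 is zincated at C2–H, its most acidic position next to O1, with TMPZnCl·LiCl in THF at 25 °C to give chromon-2-ylzinc chloride F4. Negishi coupling of F4 with F3 (Pd(OAc)2, SPhos, THF, 50 °C) then gives 12.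

Risk 2, step 2.
- **What may go wrong:** erosion of enantiofacial selectivity by a salt-promoted uncatalysed addition or by the bulky ortho silyloxy group, and Lewis-acid opening of the epoxide during the titanium stage.
- **Fallback (sets out from 2, returns at 4):** the stereocentre is set by ketone reduction instead of C–C bond formation. Direct addition of Me2C=CHMgBr to 2 in THF at −78 °C gives racemic allylic alcohol F5, and MnO2 in CH2Cl2 gives aryl alkenyl ketone F6. Corey–Bakshi–Shibata reduction with the (R)-methyl oxazaborolidine and BH3·SMe2, on the premise that the ortho-silyloxy aryl group acts as the large substituent, gives (S)-allylic alcohol F7. Hydroxyl-directed epoxidation of F7 with t-BuOOH and Ti(OiPr)4, or with buffered m-CPBA, under the same A(1,3) control gives 4.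

Risk 3, step 3.
- **What may go wrong:** Payne migration of the epoxide started by the free neighbouring alkoxide, with loss of regiocontrol in the ring closure.
- **Fallback (sets out from 4, returns at 8):** the carbinol oxygen is taken out of play before the phenoxide is released, and the protecting-group sequence is re-ordered. TESCl and imidazole in DMF give C1-O-TES epoxide F8. One equivalent of TBAF in THF at −20 °C cleaves the more labile aryl silyl ether, and the phenoxide closes ring D to give 7-allyl C3-O-TES carbinol F9. Cross metathesis as in step 4 gives 7-prenyl C3-O-TES carbinol F10, and TESOTf with 2,6-lutidine caps the tertiary alcohol to give 8.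

Further compounds
F1 | step 7 | (2R,3R)-7-allyl-5-bromo-2-(2-hydroxypropan-2-yl)-2,3-dihydro-1-benzofuran-3-ol | C=CCc1cc(Br)cc2c1O[C@@H](C(C)(C)O)[C@@H]2O
F2 | step 7 | (2R,3R)-5-bromo-2-(2-hydroxypropan-2-yl)-7-(3-methylbut-2-en-1-yl)-2,3-dihydro-1-benzofuran-3-ol | CC(C)=CCc1cc(Br)cc2c1O[C@@H](C(C)(C)O)[C@@H]2O
F3 | step 7 | (2R,3R)-5-bromo-7-(3-methylbut-2-en-1-yl)-3-(triethylsilyloxy)-2-[2-(triethylsilyloxy)propan-2-yl]-2,3-dihydro-1-benzofuran | CC(C)=CCc1cc(Br)cc2c1O[C@@H](C(C)(C)O[Si](CC)(CC)CC)[C@@H]2O[Si](CC)(CC)CC
F4 | step 7 | chloro(5,7-diacetoxy-4-oxo-4H-chromen-2-yl)zinc | CC(=O)Oc1cc(OC(C)=O)c2c(=O)cc([Zn]Cl)oc2c1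
F5 | step 2 | racemic 1-[3-allyl-2-(triisopropylsilyloxy)phenyl]-3-methylbut-2-en-1-ol | CC(C)=CC(O)c1cccc(CC=C)c1O[Si](C(C)C)(C(C)C)C(C)C
F6 | step 2 | 1-[3-allyl-2-(triisopropylsilyloxy)phenyl]-3-methylbut-2-en-1-one | CC(C)=CC(=O)c1cccc(CC=C)c1O[Si](C(C)C)(C(C)C)C(C)C
F7 | step 2 | (S)-1-[3-allyl-2-(triisopropylsilyloxy)phenyl]-3-methylbut-2-en-1-ol | CC(C)=C[C@H](O)c1cccc(CC=C)c1O[Si](C(C)C)(C(C)C)C(C)C
F8 | step 3 | triethylsilyl ether of 4 at the carbinol oxygen, (1R,2S) | CC1(C)O[C@H]1[C@H](O[Si](CC)(CC)CC)c2cccc(CC=C)c2O[Si](C(C)C)(C(C)C)C(C)C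
F9 | step 3 | 2-[(2R,3R)-7-allyl-3-(triethylsilyloxy)-2,3-dihydro-1-benzofuran-2-yl]propan-2-ol | C=CCc1cccc2c1O[C@@H](C(C)(C)O)[C@@H]2O[Si](CC)(CC)CC
F10 | step 3 | 2-[(2R,3R)-7-(3-methylbut-2-en-1-yl)-3-(triethylsilyloxy)-2,3-dihydro-1-benzofuran-2-yl]propan-2-ol | CC(C)=CCc1cccc2c1O[C@@H](C(C)(C)O)[C@@H]2O[Si](CC)(CC)CC
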